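## Retrosynthetic overview

1. Target 19 comes from cis-carbonate 17 by carbonate methanolysis and removal of two O-allyl groups. Carbonate 17 comes from chromene 15 by an asymmetric oxidative carboxylation that forms both C–O bonds at C3 and C4 of ring D.
2. Ring C of flavan 15 is closed through its C2–O1 bond by Mitsunobu etherification, with inversion, of (1R)-carbinol 14. Carbinol 14 comes from chalcone 12 by asymmetric transfer hydrogenation.
3. Chalcone 12 comes from ring B methyl ketone 9 and ring A aldehyde 11 by Claisen–Schmidt condensation.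
4. Ketone 9 comes from bis-ether 6 by a double Claisen cascade (ring D plus the C-prenyl group). Bis-ether 6 comes from 3,4-dihydroxyacetophenone by two O-alkylations.
5. Ring order: rings A and B are bought, ring D (dimethylpyran) is formed first, ring C (flavan pyran) second, and the ring D diol last.

Assumption: ring D is numbered as a chromane (O1, C2 with the two methyls, C3, C4); carbonate 5 is made rather than bought.

## Route

Step 1
Reactants: 1 3,4-dihydroxyacetophenone; 2 3-chloro-3-methylbut-1-yne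
Product: 3 1-[3-hydroxy-4-(2-methylbut-3-yn-2-yloxy)phenyl]ethanone
Conditions: K2CO3 (1.1 equiv), KI, CuI (2 mol%), DMF, 60 °C, Ar
Reagents that add atoms: none
Why: Williamson-type O-propargylation in which one equivalent of base ionises only the more acidic 4-OH (para to the acetyl group), so the tertiary propargyl ether forms at O4, the oxygen that becomes O1 of ring D.

Step 2
Reactants: 4 2-methylbut-3-en-2-ol
Product: 5 tert-butyl 2-methylbut-3-en-2-yl carbonate
Conditions: n-BuLi, THF, 0 °C; then Boc2O, 0 °C to rt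
Reagents that add atoms: di-tert-butyl dicarbonate (Boc2O), CC(C)(C)OC(=O)OC(=O)OC(C)(C)C
Why: Alkoxide acylation (Boc transfer) of the lithium alkoxide of the tertiary allylic alcohol gives the mixed carbonate used as a 1,1-dimethylallyl donor.

Step 3
Reactants: 3 1-[3-hydroxy-4-(2-methylbut-3-yn-2-yloxy)phenyl]ethanone; 5 tert-butyl 2-methylbut-3-en-2-yl carbonate
Product: 6 1-[3-(2-methylbut-3-en-2-yloxy)-4-(2-methylbut-3-yn-2-yloxy)phenyl]ethanone
Conditions: Pd(PPh3)4 (2 mol%), THF, 0 °C
Reagents that add atoms: none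
Why: Decarboxylative Tsuji–Trost O-allylation in which zerovalent palladium ionises 5 to a 1,1-dimethyl-π-allyl complex and the phenoxide attacks its more substituted terminus under kinetic control at 0 °C, giving the tertiary (reverse-prenyl) aryl ether.

Step 4
Reactants: 6 1-[3-(2-methylbut-3-en-2-yloxy)-4-(2-methylbut-3-yn-2-yloxy)phenyl]ethanone
Product: 9 1-[8-(allyloxy)-2,2-dimethyl-7-(3-methylbut-2-enyl)-2H-chromen-6-yl]ethanone, via C-prenyl phenol 7 (not isolated), via chromenol ketone 8 (not isolated)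
Conditions: DMF, 155 °C (sealed tube), 3 h; then rt, K2CO3, allyl bromide
Reagents that add atoms: allyl bromide, C=CCBr
Why: Tandem aromatic Claisen rearrangements followed by Williamson O-allylation, in which the allyl aryl ether shifts [3,3] to its only free ortho carbon to give the C-prenyl phenol, the propargyl aryl ether shifts [3,3] to C5 and closes ring D by [1,5]-H shift and 6π oxa-electrocyclisation, and the unmasked hindered phenol is capped in the same flask.

Step 5
Reactants: 10 2,4-dihydroxybenzaldehyde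
Product: 11 4-(allyloxy)-2-hydroxybenzaldehyde
Conditions: allyl bromide (1.0 equiv), K2CO3 (1.0 equiv), acetone, rt
Reagents that add atoms: allyl bromide, C=CCBr
Why: Williamson etherification that is selective for the 4-OH because the 2-OH is held in a hydrogen bond to the aldehyde.

Step 6
Reactants: 9 1-[8-(allyloxy)-2,2-dimethyl-7-(3-methylbut-2-enyl)-2H-chromen-6-yl]ethanone; 11 4-(allyloxy)-2-hydroxybenzaldehyde
Product: 12 (E)-3-[4-(allyloxy)-2-hydroxyphenyl]-1-[8-(allyloxy)-2,2-dimethyl-7-(3-methylbut-2-enyl)-2H-chromen-6-yl]prop-2-en-1-one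
Conditions: KOH (50% aq.), EtOH, rt, 24–48 h
Reagents that add atoms: none
Why: Claisen–Schmidt aldol condensation of the methyl ketone enolate with the aldehyde, with E1cB loss of water giving the (E)-enone.

Step 7
Reactants: 12 (E)-3-[4-(allyloxy)-2-hydroxyphenyl]-1-[8-(allyloxy)-2,2-dimethyl-7-(3-methylbut-2-enyl)-2H-chromen-6-yl]prop-2-en-1-one
Product: 14 (1R)-3-[4-(allyloxy)-2-hydroxyphenyl]-1-[8-(allyloxy)-2,2-dimethyl-7-(3-methylbut-2-enyl)-2H-chromen-6-yl]propan-1-ol, via dihydrochalcone 13 (not isolated)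
Conditions: RuCl[(R,R)-TsDPEN](p-cymene) (2 mol%), HCO2H/Et3N (5:2), EtOAc, 40 °C
Reagents that add atoms: none
Why: Noyori–Ikariya asymmetric transfer hydrogenation in which the ruthenium hydride first reduces the polarised enone C=C and then the aryl ketone through the CH/π-controlled outer-sphere transition state, which with the (R,R) ligand gives the (R)-carbinol as for acetophenone while the prenyl, allyl and chromene C=C bonds are untouched.

Step 8
Reactants: 14 (1R)-3-[4-(allyloxy)-2-hydroxyphenyl]-1-[8-(allyloxy)-2,2-dimethyl-7-(3-methylbut-2-enyl)-2H-chromen-6-yl]propan-1-ol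
Product: 15 (2S)-7-(allyloxy)-2-[8-(allyloxy)-2,2-dimethyl-7-(3-methylbut-2-enyl)-2H-chromen-6-yl]chromane
Conditions: PPh3, DIAD, toluene (0.02 M), 0 °C to rt
Reagents that add atoms: none
Why: Intramolecular Mitsunobu etherification in which the phenol displaces the alkoxyphosphonium of the benzylic alcohol in an SN2 6-exo-tet closure with inversion, so the (1R)-carbinol gives the (2S)-flavan and ring C is formed through its C2–O1 bond.

Step 9
Reactants: 15 (2S)-7-(allyloxy)-2-[8-(allyloxy)-2,2-dimethyl-7-(3-methylbut-2-enyl)-2H-chromen-6-yl]chromane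
Product: 17 (3R,4R)-8-(allyloxy)-6-[(2S)-7-(allyloxy)chroman-2-yl]-2,2-dimethyl-7-(3-methylbut-2-enyl)chromane-3,4-diyl carbonate (cis cyclic carbonate), via epoxide 16 (not isolated)
Conditions: (R,R)-Mn(salen)Cl (5 mol%), 4-phenylpyridine N-oxide (20 mol%), PhIO (1.1 equiv), CH2Cl2, 0 °C; then nBu4NBr (10 mol%), CO2 (10 bar), 40 °C [salen = N,N'-bis(3,5-di-tert-butylsalicylidene)cyclohexane-1,2-diamine dianion]
Reagents that add atoms: iodosylbenzene (PhIO), O=Ic1ccccc1; carbon dioxide, O=C=O
Why: Proposed new method: asymmetric oxidative carboxylation of an alkene to a cis-cyclic carbonate by one chiral (salen)manganese chloride, in which the oxo-manganese species made from PhIO transfers oxygen to the conjugated cis-alkene through a benzylic radical (so the isolated prenyl and allyl C=C bonds are left alone) and with the (R,R) ligand gives the (3R,4R)-epoxide 16 as for other 2,2-dimethylchromenes; the same complex of trivalent manganese then acts as Lewis acid while bromide opens the epoxide at benzylic C4, the C3 alkoxide takes up CO2 and the carbonate closes back onto C4, and because the C3–O bond is never broken and only a cis-fused five-membered ring can close, the cis-(3R,4R) carbonate results whether closure is SN2 (double inversion) or passes through the benzylic cation; the closest known reactions are the Jacobsen–Katsuki epoxidation of chromenes and the metal-salen/halide cycloaddition of CO2 to epoxides, which have not been merged into one enantioselective alkene-to-carbonate process.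

Step 10
Reactants: 17 (3R,4R)-8-(allyloxy)-6-[(2S)-7-(allyloxy)chroman-2-yl]-2,2-dimethyl-7-(3-methylbut-2-enyl)chromane-3,4-diyl carbonate
Product: 19 (3R,4R)-6-[(2S)-7-hydroxychroman-2-yl]-2,2-dimethyl-7-(3-methylbut-2-enyl)chromane-3,4,8-triol, via bis-allyl cis-diol 18 (not isolated)
Conditions: K2CO3 (0.5 equiv), MeOH, rt, 1 h; then Pd(PPh3)4 (5 mol%), degassed, rt
Reagents that add atoms: none
Why: Carbonate methanolysis followed by Tsuji–Trost-type deallylation, in which methoxide cleaves only acyl–oxygen bonds so C3 and C4 keep their configuration and zerovalent palladium then transfers both aryl-bound allyl groups to methoxide without touching the prenyl group or the acid-sensitive benzylic cis-diol.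

Stereocentres: C2 of the flavan is set in step 7 and inverted to (S) in step 8. C3 and C4 of ring D are set in step 9 and are not touched in step 10; the final product is the (2S,3R,4R) cis-diol of the target SMILES.

## Compound list

1 | 1-(3,4-dihydroxyphenyl)ethanone (3,4-dihydroxyacetophenone) | CC(=O)c1ccc(O)c(O)c1 | starting material
2 | 3-chloro-3-methylbut-1-yne | C#CC(C)(C)Cl | starting material
3 | 1-[3-hydroxy-4-(2-methylbut-3-yn-2-yloxy)phenyl]ethanone | CC(=O)c1ccc(OC(C)(C)C#C)c(O)c1 | intermediate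
4 | 2-methylbut-3-en-2-ol | C=CC(C)(C)O | starting material
5 | tert-butyl 2-methylbut-3-en-2-yl carbonate | C=CC(C)(C)OC(=O)OC(C)(C)C | intermediate
6 | 1-[3-(2-methylbut-3-en-2-yloxy)-4-(2-methylbut-3-yn-2-yloxy)phenyl]ethanone | CC(=O)c1ccc(OC(C)(C)C#C)c(OC(C)(C)C=C)c1 | intermediate
7 | 1-[3-hydroxy-2-(3-methylbut-2-enyl)-4-(2-methylbut-3-yn-2-yloxy)phenyl]ethanone | CC(=O)c1ccc(OC(C)(C)C#C)c(O)c1CC=C(C)C | intermediate
8 | 1-[8-hydroxy-2,2-dimethyl-7-(3-methylbut-2-enyl)-2H-chromen-6-yl]ethanone | CC(=O)c1cc2C=CC(C)(C)Oc2c(O)c1CC=C(C)C | intermediate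
9 | 1-[8-(allyloxy)-2,2-dimethyl-7-(3-methylbut-2-enyl)-2H-chromen-6-yl]ethanone | CC(=O)c1cc2C=CC(C)(C)Oc2c(OCC=C)c1CC=C(C)C | intermediate
10 | 2,4-dihydroxybenzaldehyde | O=Cc1ccc(O)cc1O | starting material
11 | 4-(allyloxy)-2-hydroxybenzaldehyde | O=Cc1ccc(OCC=C)cc1O | intermediate
12 | (E)-3-[4-(allyloxy)-2-hydroxyphenyl]-1-[8-(allyloxy)-2,2-dimethyl-7-(3-methylbut-2-enyl)-2H-chromen-6-yl]prop-2-en-1-one | O=C(/C=C/c1ccc(OCC=C)cc1O)c1cc2C=CC(C)(C)Oc2c(OCC=C)c1CC=C(C)C | intermediate
13 | 3-[4-(allyloxy)-2-hydroxyphenyl]-1-[8-(allyloxy)-2,2-dimethyl-7-(3-methylbut-2-enyl)-2H-chromen-6-yl]propan-1-one | O=C(CCc1ccc(OCC=C)cc1O)c1cc2C=CC(C)(C)Oc2c(OCC=C)c1CC=C(C)C | intermediate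
14 | (1R)-3-[4-(allyloxy)-2-hydroxyphenyl]-1-[8-(allyloxy)-2,2-dimethyl-7-(3-methylbut-2-enyl)-2H-chromen-6-yl]propan-1-ol | O[C@H](CCc1ccc(OCC=C)cc1O)c1cc2C=CC(C)(C)Oc2c(OCC=C)c1CC=C(C)C | intermediate
15 | (2S)-7-(allyloxy)-2-[8-(allyloxy)-2,2-dimethyl-7-(3-methylbut-2-enyl)-2H-chromen-6-yl]chromane | CC(C)=CCc1c([C@@H]2CCc3ccc(OCC=C)cc3O2)cc2C=CC(C)(C)Oc2c1OCC=C | intermediate
16 | (3R,4R)-3,4-epoxide of 15 (cis-fused oxirane on ring D, flavan centre 2S) | CC(C)=CCc1c([C@@H]2CCc3ccc(OCC=C)cc3O2)cc2c(c1OCC=C)OC(C)(C)[C@@H]3O[C@H]23 | intermediate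
17 | (3R,4R)-8-(allyloxy)-6-[(2S)-7-(allyloxy)chroman-2-yl]-2,2-dimethyl-7-(3-methylbut-2-enyl)chromane-3,4-diyl carbonate (cis cyclic carbonate) | CC(C)=CCc1c([C@@H]2CCc3ccc(OCC=C)cc3O2)cc2c(c1OCC=C)OC(C)(C)[C@@H]3OC(=O)O[C@H]23 | intermediate
18 | (3R,4R)-8-(allyloxy)-6-[(2S)-7-(allyloxy)chroman-2-yl]-2,2-dimethyl-7-(3-methylbut-2-enyl)chromane-3,4-diol (cis-diol) | CC(C)=CCc1c([C@@H]2CCc3ccc(OCC=C)cc3O2)cc2c(c1OCC=C)OC(C)(C)[C@H](O)[C@@H]2O | intermediate
19 | (3R,4R)-6-[(2S)-7-hydroxychroman-2-yl]-2,2-dimethyl-7-(3-methylbut-2-enyl)chromane-3,4,8-triol (cis-diol) | CC(C)=CCc1c([C@@H]2CCc3ccc(O)cc3O2)cc2c(c1O)OC(C)(C)[C@H](O)[C@@H]2O | target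

## Step count and risks

Total steps: 10. Longest linear sequence: 8 (steps 1, 3, 4, 6, 7, 8, 9, 10).

The three steps most likely to fail:

**Step 9 (the proposed new oxidative carboxylation).** The risks are slow CO2 insertion at the hindered epoxide, Lewis-acid rearrangement of epoxide 16 to a chromanone, and incomplete chemoselectivity of the oxo transfer. The fallback sets out from 15 and comes back at 17. It gives up the one-flask, single-catalyst idea and uses two separately known reactions, each with its own catalyst. First, Jacobsen–Katsuki epoxidation of 15 with (R,R)-Mn(salen)Cl, buffered NaOCl (pH 11.3) and 4-phenylpyridine N-oxide in CH2Cl2 at 0 °C, with epoxide 16 isolated on triethylamine-deactivated silica. Second, halide-catalysed CO2 cycloaddition with [Al(salen)]2O and nBu4NBr (CO2 10 bar, 50 °C), which is known to go with net retention and gives 17. No compound outside the list is made (F0).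

**Step 4 (one-flask double Claisen cascade and allylation).** The risks are competing pathways of the two ethers at 155 °C and loss of the tertiary allyl group. The fallback sets out from 3 and comes back at 8. It separates and reorders the two sigmatropic events. Compound 3 is heated alone (N,N-diethylaniline, 190 °C), so only the propargyl ether rearranges and cyclises, giving 1-(8-hydroxy-2,2-dimethyl-2H-chromen-6-yl)ethanone F1. F1 is O-alkylated with 5 and Pd(PPh3)4 (THF, 0 °C) to 1-[2,2-dimethyl-8-(2-methylbut-3-en-2-yloxy)-2H-chromen-6-yl]ethanone F2. F2 undergoes the allyl aryl Claisen shift on its own at 120 °C (toluene, sealed tube) to give 8, which is isolated and allylated to 9 as in step 4.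

**Step 8 (Mitsunobu closure).** The ring D oxygen sits para to the carbinol carbon and the prenyl group is ortho, so ionisation and loss of ee are possible. The fallback sets out from 9 and comes back at 15. It forms the ring C oxygen bond from the other side, as an aryl C–O bond, with retention. Commercial 2-bromo-4-hydroxybenzaldehyde F3 is allylated (allyl bromide, K2CO3, acetone) to 4-(allyloxy)-2-bromobenzaldehyde F4. F4 is condensed with 9 (KOH, EtOH) to the bromo chalcone F5. Transfer hydrogenation with the enantiomeric catalyst RuCl[(S,S)-TsDPEN](p-cymene) (HCO2H/Et3N) gives, through the saturated bromo ketone F6, the (1S)-bromo alcohol F7. Intramolecular Ullmann-type etherification (CuI, 3,4,7,8-tetramethyl-1,10-phenanthroline, Cs2CO3, toluene, 110 °C) then closes ring C without touching the stereocentre and gives 15.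

Further compounds
F1 | step 4 | 1-(8-hydroxy-2,2-dimethyl-2H-chromen-6-yl)ethanone | CC(=O)c1cc2C=CC(C)(C)Oc2c(O)c1
F2 | step 4 | 1-[2,2-dimethyl-8-(2-methylbut-3-en-2-yloxy)-2H-chromen-6-yl]ethanone | CC(=O)c1cc2C=CC(C)(C)Oc2c(OC(C)(C)C=C)c1
F3 | step 8 | 2-bromo-4-hydroxybenzaldehyde | O=Cc1ccc(O)cc1Br
F4 | step 8 | 4-(allyloxy)-2-bromobenzaldehyde | O=Cc1ccc(OCC=C)cc1Br
F5 | step 8 | (E)-3-[4-(allyloxy)-2-bromophenyl]-1-[8-(allyloxy)-2,2-dimethyl-7-(3-methylbut-2-enyl)-2H-chromen-6-yl]prop-2-en-1-one | O=C(/C=C/c1ccc(OCC=C)cc1Br)c1cc2C=CC(C)(C)Oc2c(OCC=C)c1CC=C(C)C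
F6 | step 8 | 3-[4-(allyloxy)-2-bromophenyl]-1-[8-(allyloxy)-2,2-dimethyl-7-(3-methylbut-2-enyl)-2H-chromen-6-yl]propan-1-one | O=C(CCc1ccc(OCC=C)cc1Br)c1cc2C=CC(C)(C)Oc2c(OCC=C)c1CC=C(C)C
F7 | step 8 | (1S)-3-[4-(allyloxy)-2-bromophenyl]-1-[8-(allyloxy)-2,2-dimethyl-7-(3-methylbut-2-enyl)-2H-chromen-6-yl]propan-1-ol | O[C@@H](CCc1ccc(OCC=C)cc1Br)c1cc2C=CC(C)(C)Oc2c(OCC=C)c1CC=C(C)C
F0 | step 9 | none | none
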